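# Proposed synthesis of CNP0326301.1: (R)-1-(5,8-dihydroxy-1,4-dioxo-1,4-dihydronaphthalen-2-yl)-2,2-dimethylcyclobutyl angelate

## Analysis of the target

The target is a naphthazarin (5,8-dihydroxy-1,4-naphthoquinone, rings A and B) that carries a cyclobutane (ring C) at C2 through the fully substituted carbon C1'. C1' is the only stereocentre; it bears the quinone carbon, the ester oxygen, the gem-dimethyl carbon C2' and the methylene C4', and it is R. The stereochemical problem is therefore absolute control at one tetrasubstituted carbinol carbon wedged between a quaternary carbon and an ortho-substituted ring. The ester is an angelate, (Z)-2-methylbut-2-enoate, which isomerises to the E isomer under basic, nucleophilic or strongly acidic conditions, and as a tertiary ester it can ionise while C1' is attached to an electron-rich arene. The naphthazarin is redox-active, acidic and chelating, so it has to travel in masked form; its two rings exchange roles by fast tautomerism, so a side chain on ring A or on ring B leads to the same substance. The main difficulty is a four-membered ring with two adjacent fully substituted carbons, one of them an oxygenated stereocentre. The plan rests on the fact that the ring bonds C1'–C2' and C3'–C4' join two two-carbon units: C1'–C4' is an arylalkyne, and C2'–C3' is a dimethylketene equivalent, provided C3' is carried for a time as a carbonyl. That carbonyl makes C1' the β-carbon of an enone, so a chiral catalyst can set the stereocentre.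

## Retrosynthetic reasoning

**Unmasking the naphthazarin (23 from 19).** The free naphthazarin is left to the end because it would not survive amide activation, copper–boryl chemistry or hydride reagents. Working backwards, 23 becomes the fully oxidised tetraone 22, and each quinoid ring of 22 becomes a pair of methyl ethers, through the ring-isomeric dimethoxy quinones 20 and 21, in the tetramethoxynaphthalene ester 19. Forward, one oxidant removes all four methyl groups by oxidative demethylation of both rings, and a two-electron reduction in the same flask brings 22 down to 23. Which ring is oxidised first does not matter, because 20 and 21 converge on 22.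

**Ester C–O bond (19 from 15 and 16).** The acyl–oxygen bond is cut so that the angelate arrives late. It is an isomerisable Michael acceptor and would not tolerate the borylation or the hydride steps. The forward reaction has to acylate a very hindered tertiary alcohol without Z-to-E isomerisation, which points to the pre-formed alkoxide 18 and the activated anhydride 17.

**C1'–O from C1'–B (15 from 14).** The tertiary alcohol is traced back to a tertiary boronic ester, since boron-to-oxygen exchange runs with retention. Boron is kept until the ring carbonyl is gone. A hydroxyl group at C1' with the ring carbonyl still in place would be a strained aldol and would open by retro-aldol cleavage, while the β-boryl ketone 11 has no such path.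

**Removing the temporary carbonyl (14 from 12, and 12 from 11).** C3' is a methylene in the target, so the ketone of 11 is only a handle. It is taken out through the tosylhydrazone 12 under hydride conditions that leave the C–B bond and the arene alone.

**C1'–B bond and the stereocentre (11 from 10).** Cutting the C–B bond gives the flat enone 10, in which C1' is the β-carbon. A copper–boryl species with a chiral bisphosphine adds boron to that carbon, and the ligand chooses the face. The stereocentre is thus set by the catalyst alone, on a substrate with no other stereochemistry.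

**The four-membered ring (10 from 6 and 7).** Both C1'–C2' and C3'–C4' are cut. This is the only disconnection that brings in the gem-dimethyl group, the aryl group and all four ring carbons in one step from two simple partners. Amide 7 supplies C2' with its two methyl groups and C3' as the future carbonyl. Alkyne 6 supplies C4' and C1'. The forward reaction goes through keteniminium salt 8 and iminium salt 9 and must place the aryl carbon next to the gem-dimethyl carbon.

**The arylalkyne (6 from 5, 5 from 3, 3 from 1).** The ethynyl carbon is added by one-carbon homologation of aldehyde 5. The aldehyde comes from formylation of the symmetric tetramethoxynaphthalene 3, in which all four open positions are equivalent. Compound 3 comes from naphthazarin 1 by reductive methylation through 2. A halogenation and cross-coupling sequence to the same alkyne would take one step more.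

## Alternatives that were turned down

**Alternative 1: ring B built by an aryne cycloaddition.** The disconnection cuts C4a–C4 and C8a–C1 of the naphthalene. A fluoride source would release 3,6-dimethoxybenzyne A2 from the silyl triflate A1, and A2 would add across C2 and C5 of the furyl ester A3 to give the oxygen-bridged dihydronaphthalene A4.
- For it: the route is convergent, the side chain arrives complete with stereocentre and ester, and only two methyl ethers have to be removed at the end. On these points it is stronger than the chosen route, which is linear and has to strip four methyl ethers at the end.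
- Against it: the key step does not solve the real problem. A3 already contains the congested chiral cyclobutyl carbinol, and making it in one enantiomeric form is no easier than what the chosen route does.
- Against it: A4 holds a tertiary allylic ester next to a strained oxygen bridge. Opening the bridge of A4 needs acid, which invites ionisation at C1', and it is followed by oxidation to the quinone stage and a demethylation of the same kind.
- Comparison: the chosen strategy uses its key step to build the difficult ring and leaves a clean, catalyst-controlled step for the stereocentre.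

**Alternative 2: ring contraction by photodecarbonylation in the crystal.** The disconnection is C1'–C2'. Irradiation of the crystalline hydroxy ketone A5 would break both bonds to the carbonyl carbon, extrude the carbonyl group and join the two radical centres to give the cyclobutanol A6.
- For it: the step forms exactly the most hindered bond, between the two fully substituted carbons. It should do so with retention, because the radical pair is held by the lattice, and both radicals are well stabilised. A five-membered precursor is also easy to assemble. On directness it is the strongest of the four ideas.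
- Against it: the outcome depends on crystallinity and packing of one particular enantioenriched compound. That cannot be predicted, and it scales poorly.
- Against it: A6 carries only a dimethoxyphenyl group, so the second carbocycle of the naphthazarin would have to be annulated afterwards, over several steps, in the presence of the sensitive tertiary benzylic alcohol.
- Comparison: the chosen route brings in the whole naphthalene before the ring is made and relies only on solution-phase polar chemistry.

**Alternative 3: cyclisation of a lithiated benzylic carbamate.** The disconnection is C1'–C4'. A strong alkyllithium base with a diamine would deprotonate the benzylic carbon of the chloro carbamate A7, and the carbanion would displace the primary chloride to give the cyclobutyl carbamate A8.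
- For it: the stereocentre comes from an easily made secondary benzylic alcohol, and no carbonyl has to be removed afterwards. On paper this is the shortest sequence after the key step, and on step economy it beats the chosen route.
- Against it: several uncertainties fall on one step.
  - Closure of a four-membered ring by displacement is slow. It has to outrun racemisation of the benzylic organolithium, 1,2-migration of the carbamoyl group and ring lithiation next to the methoxy groups.
  - The benzylic proton is flanked by a quaternary carbon, so deprotonation is hindered.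
  - The steric course (retention or inversion) is not secure for an intramolecular alkylation. A7 is drawn as the S enantiomer, which is the right one only if the alkylation runs with inversion; with retention its antipode would be needed.
  - The diisopropylcarbamate of the tertiary alcohol in A8 is hard to remove before the angelate can go on.
- Comparison: the chosen route is longer, but it separates ring construction, where no stereochemistry is at stake, from the stereo-setting step, for which both ligand antipodes are available.

Key step: step 4

**Remarks on the chemistry**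
- Naphthazarins interconvert rapidly between the 2-substituted and 6-substituted tautomers. The target is drawn as the tautomer with the side chain on the quinoid ring, and both are treated as the same substance.
- The spatial arrangement at C1' stays the same from 11 to 23. The descriptor changes (R in 11, S in 12 to 14, R from 15 on) only because the CIP priorities of the neighbours change.
- The sense of induction of the ligand in step 5 cannot be fixed in advance for this substrate. The antipode that gives (R)-11 is the one to be used.

## Route

Step 1
Reactants: 1 naphthazarin (5,8-dihydroxy-1,4-naphthoquinone)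
Product: 3 1,4,5,8-tetramethoxynaphthalene, via naphthalene-1,4,5,8-tetrol 2 (not isolated)
Conditions: Na2S2O4, aq. NaOH, Bu4NBr, Me2SO4, THF/H2O, N2, 0 °C to rt
Reagents that add atoms: dimethyl sulfate, COS(=O)(=O)OC
Why: Reductive methylation; dithionite reduces the quinone to the tetraphenol 2, whose phenoxides are O-methylated under phase transfer before air can reoxidise them.

Step 2
Reactants: 3 1,4,5,8-tetramethoxynaphthalene
Product: 5 1,4,5,8-tetramethoxynaphthalene-2-carbaldehyde, via aryl iminium chloride 4 (not isolated)
Conditions: POCl3, DMF, CHCl3, 0 °C to reflux; then aq. NaOAc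
Reagents that add atoms: N,N-dimethylformamide, CN(C)C=O; water, O
Why: Vilsmeier–Haack formylation of a very electron-rich arene; the four free positions of 3 are equivalent, and the first formyl group deactivates the ring against a second one.

Step 3
Reactants: 5 1,4,5,8-tetramethoxynaphthalene-2-carbaldehyde
Product: 6 2-ethynyl-1,4,5,8-tetramethoxynaphthalene
Conditions: dimethyl (1-diazo-2-oxopropyl)phosphonate, K2CO3, MeOH, 0 °C to rt
Reagents that add atoms: dimethyl (1-diazo-2-oxopropyl)phosphonate, COP(=O)(OC)C(=[N+]=[N-])C(C)=O
Why: Seyferth–Gilbert homologation in the Ohira–Bestmann form; methoxide removes the acetyl group, the diazophosphonate anion olefinates the aldehyde, and the diazoalkene loses N2 with 1,2-hydrogen shift to give the terminal alkyne under mild base.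

Step 4
Reactants: 6 2-ethynyl-1,4,5,8-tetramethoxynaphthalene; 7 N,N-dimethylisobutyramide
Product: 10 4,4-dimethyl-3-(1,4,5,8-tetramethoxynaphthalen-2-yl)cyclobut-2-en-1-one, via tetramethylketeniminium triflate 8 (not isolated), via cyclobuteniminium triflate 9 (not isolated)
Conditions: 7, Tf2O, 2,4,6-collidine, ClCH2CH2Cl, −20 °C to rt; then 6, rt to 60 °C; then H2O
Reagents that add atoms: water, O
Why: Tf2O triflates the oxygen of amide 7 and collidine removes the α-proton, so the α-triflyloxy enamine ionises to keteniminium salt 8 before any alkyne is present. The terminal carbon of alkyne 6 attacks the central carbon of 8 (bond C3'–C4'), which leaves a vinyl cation on the aryl-bearing carbon that the 1-methoxy group and the electron-rich naphthalene stabilise. The enamine carbon carrying the two methyl groups then closes onto this cation (bond C1'–C2'), which completes the four-membered ring in a stepwise polar [2+2]; the enamine double bond lies inside the new ring and the cationic carbon is digonal. This gives iminium salt 9, and water hydrolyses it to enone 10. The closest known reaction type is the keteniminium–alkyne [2+2] cycloaddition that leads to cyclobutenones. No stereocentre is formed. The step needs regioselectivity, aryl carbon next to the gem-dimethyl carbon, which the aryl-stabilised vinyl cation secures. It also needs chemoselectivity for the alkyne over the free ring positions of the arene, which the higher nucleophilicity of the ethynyl terminus and the preformation of 8 (no free Tf2O meets 6) secure.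

Step 5
Reactants: 10 4,4-dimethyl-3-(1,4,5,8-tetramethoxynaphthalen-2-yl)cyclobut-2-en-1-one
Product: 11 (3R)-2,2-dimethyl-3-(4,4,5,5-tetramethyl-1,3,2-dioxaborolan-2-yl)-3-(1,4,5,8-tetramethoxynaphthalen-2-yl)cyclobutan-1-one
Conditions: CuCl (cat.), chiral 2,3-bis(tert-butylmethylphosphino)quinoxaline (cat.; enantiomer as required for (R)-11), NaOtBu (cat.), B2pin2, MeOH, THF, rt
Reagents that add atoms: bis(pinacolato)diboron, CC1(C)OB(OC1(C)C)B1OC(C)(C)C(C)(C)O1
Why: Copper-catalysed enantioselective conjugate borylation of a β,β-disubstituted cyclic enone to a tertiary boronate; the ligated copper–boryl species adds across the strained enone with boron at the β-carbon, and methanol protonates the copper enolate. The chiral bisphosphine distinguishes the two faces of the planar β-carbon (aryl flank against gem-dimethyl flank) and so sets C1', the only stereocentre.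

Step 6
Reactants: 11 (3R)-2,2-dimethyl-3-(4,4,5,5-tetramethyl-1,3,2-dioxaborolan-2-yl)-3-(1,4,5,8-tetramethoxynaphthalen-2-yl)cyclobutan-1-one
Product: 12 N'-[(3S)-2,2-dimethyl-3-(4,4,5,5-tetramethyl-1,3,2-dioxaborolan-2-yl)-3-(1,4,5,8-tetramethoxynaphthalen-2-yl)cyclobutylidene]-4-methylbenzenesulfonohydrazide (C=N isomers)
Conditions: TsNHNH2, MeOH, rt to 50 °C
Reagents that add atoms: p-toluenesulfonohydrazide, Cc1ccc(cc1)S(=O)(=O)NN
Why: Condensation of a strained, reactive cyclobutanone with a sulfonyl hydrazide under near-neutral conditions; the boronate and the stereocentre are not touched.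

Step 7
Reactants: 12 N'-[(3S)-2,2-dimethyl-3-(4,4,5,5-tetramethyl-1,3,2-dioxaborolan-2-yl)-3-(1,4,5,8-tetramethoxynaphthalen-2-yl)cyclobutylidene]-4-methylbenzenesulfonohydrazide
Product: 14 2-[(1S)-2,2-dimethyl-1-(1,4,5,8-tetramethoxynaphthalen-2-yl)cyclobutyl]-4,4,5,5-tetramethyl-1,3,2-dioxaborolane, via tosylhydrazine 13 (not isolated)
Conditions: catecholborane, CHCl3, 0 °C to rt; then NaOAc·3H2O, reflux
Reagents that add atoms: none
Why: Caglioti-type reduction of a tosylhydrazone; hydride adds to C=N to give 13, acetate induces loss of sulfinate, and the alkyl diazene loses N2 to leave the methylene group C3'. The conditions are neither acidic nor oxidising, so the tertiary boronate, which is not at the reacting carbon, keeps its configuration.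

Step 8
Reactants: 14 2-[(1S)-2,2-dimethyl-1-(1,4,5,8-tetramethoxynaphthalen-2-yl)cyclobutyl]-4,4,5,5-tetramethyl-1,3,2-dioxaborolane
Product: 15 (1R)-2,2-dimethyl-1-(1,4,5,8-tetramethoxynaphthalen-2-yl)cyclobutan-1-ol
Conditions: 30% H2O2, aq. NaOH, THF, 0 °C to rt
Reagents that add atoms: hydrogen peroxide, OO
Why: Oxidation of a boronic ester; hydroperoxide adds to boron and the tertiary carbon migrates from boron to oxygen with retention, so the configuration set in step 5 is carried into the C–O bond. With C3' now a methylene, the alcohol has no retro-aldol path.

Step 9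
Reactants: 15 (1R)-2,2-dimethyl-1-(1,4,5,8-tetramethoxynaphthalen-2-yl)cyclobutan-1-ol; 16 angelic acid, (Z)-2-methylbut-2-enoic acid
Product: 19 (1R)-2,2-dimethyl-1-(1,4,5,8-tetramethoxynaphthalen-2-yl)cyclobutyl (2Z)-2-methylbut-2-enoate, via angelic 2,4,6-trichlorobenzoic anhydride 17 (not isolated), via lithium alkoxide 18 (not isolated)
Conditions: 16, 2,4,6-Cl3C6H2COCl, Et3N, toluene, rt, filtered; separately 15, LiN(SiMe3)2, THF, −78 °C; then combined, −78 to 0 °C
Reagents that add atoms: none
Why: Yamaguchi-type mixed anhydride acylation of a pre-formed tertiary alkoxide; 18 attacks the less hindered angeloyl carbonyl of 17. With no free base or nucleophilic catalyst at raised temperature, the Z double bond should not isomerise, and the stereocentre is not involved.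

Step 10
Reactants: 19 (1R)-2,2-dimethyl-1-(1,4,5,8-tetramethoxynaphthalen-2-yl)cyclobutyl (2Z)-2-methylbut-2-enoate
Product: 23 (1R)-1-(5,8-dihydroxy-1,4-dioxo-1,4-dihydronaphthalen-2-yl)-2,2-dimethylcyclobutyl (2Z)-2-methylbut-2-enoate, via dimethoxy quinone 20 (not isolated), via ring-isomeric dimethoxy quinone 21 (not isolated), via naphthalene-1,4,5,8-tetraone 22 (not isolated)
Conditions: AgO (excess), 6 M HNO3, 1,4-dioxane, 0 °C to rt; then aq. Na2S2O4, 0 °C
Reagents that add atoms: water, O
Why: Oxidative demethylation of p-dimethoxyarenes by divalent silver in nitric acid; each ring is oxidised in two one-electron steps with ipso addition of water and loss of methanol, the first ring (either one, hence 20 and 21) quickly and the deactivated second ring more slowly, so that both isomers converge on tetraone 22. Dithionite then reduces 22 by two electrons to the naphthazarin 23, whose ring tautomers equilibrate, so the ring that was oxidised first is of no consequence. The ester carbonyl, the electron-poor Z alkene and C1' take no part.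

## Compound list

1 | naphthazarin (5,8-dihydroxy-1,4-naphthoquinone) | O=C1C=CC(=O)c2c(O)ccc(O)c12 | starting material
2 | naphthalene-1,4,5,8-tetrol | Oc1ccc(O)c2c(O)ccc(O)c12 | intermediate (not isolated)
3 | 1,4,5,8-tetramethoxynaphthalene | COc1ccc(OC)c2c(OC)ccc(OC)c12 | intermediate
4 | N,N-dimethyl-1-(1,4,5,8-tetramethoxynaphthalen-2-yl)methaniminium chloride | C[N+](C)=Cc1cc(OC)c2c(OC)ccc(OC)c2c1OC.[Cl-] | intermediate (not isolated)
5 | 1,4,5,8-tetramethoxynaphthalene-2-carbaldehyde | O=Cc1cc(OC)c2c(OC)ccc(OC)c2c1OC | intermediate
6 | 2-ethynyl-1,4,5,8-tetramethoxynaphthalene | C#Cc1cc(OC)c2c(OC)ccc(OC)c2c1OC | intermediate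
7 | N,N-dimethylisobutyramide | CC(C)C(=O)N(C)C | starting material
8 | N,N-dimethyl-N-(2-methylprop-1-en-1-ylidene)ammonium trifluoromethanesulfonate (tetramethylketeniminium triflate) | CC(C)=C=[N+](C)C.[O-]S(=O)(=O)C(F)(F)F | intermediate (not isolated)
9 | N-[4,4-dimethyl-3-(1,4,5,8-tetramethoxynaphthalen-2-yl)cyclobut-2-en-1-ylidene]-N-methylmethanaminium trifluoromethanesulfonate | C[N+](C)=C1C=C(c2cc(OC)c3c(OC)ccc(OC)c3c2OC)C1(C)C.[O-]S(=O)(=O)C(F)(F)F | intermediate (not isolated)
10 | 4,4-dimethyl-3-(1,4,5,8-tetramethoxynaphthalen-2-yl)cyclobut-2-en-1-one | O=C1C=C(c2cc(OC)c3c(OC)ccc(OC)c3c2OC)C1(C)C | intermediate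
11 | (3R)-2,2-dimethyl-3-(4,4,5,5-tetramethyl-1,3,2-dioxaborolan-2-yl)-3-(1,4,5,8-tetramethoxynaphthalen-2-yl)cyclobutan-1-one | CC1(C)OB(OC1(C)C)[C@]1(c2cc(OC)c3c(OC)ccc(OC)c3c2OC)CC(=O)C1(C)C | intermediate
12 | N'-[(3S)-2,2-dimethyl-3-(4,4,5,5-tetramethyl-1,3,2-dioxaborolan-2-yl)-3-(1,4,5,8-tetramethoxynaphthalen-2-yl)cyclobutylidene]-4-methylbenzenesulfonohydrazide | CC1(C)OB(OC1(C)C)[C@]1(c2cc(OC)c3c(OC)ccc(OC)c3c2OC)CC(=NNS(=O)(=O)c2ccc(C)cc2)C1(C)C | intermediate
13 | N'-[(3S)-2,2-dimethyl-3-(4,4,5,5-tetramethyl-1,3,2-dioxaborolan-2-yl)-3-(1,4,5,8-tetramethoxynaphthalen-2-yl)cyclobutyl]-4-methylbenzenesulfonohydrazide (both epimers at the nitrogen-bearing carbon) | CC1(C)OB(OC1(C)C)[C@]1(c2cc(OC)c3c(OC)ccc(OC)c3c2OC)CC(NNS(=O)(=O)c2ccc(C)cc2)C1(C)C | intermediate (not isolated)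
14 | 2-[(1S)-2,2-dimethyl-1-(1,4,5,8-tetramethoxynaphthalen-2-yl)cyclobutyl]-4,4,5,5-tetramethyl-1,3,2-dioxaborolane | CC1(C)OB(OC1(C)C)[C@]1(c2cc(OC)c3c(OC)ccc(OC)c3c2OC)CCC1(C)C | intermediate
15 | (1R)-2,2-dimethyl-1-(1,4,5,8-tetramethoxynaphthalen-2-yl)cyclobutan-1-ol | O[C@]1(c2cc(OC)c3c(OC)ccc(OC)c3c2OC)CCC1(C)C | intermediate
16 | angelic acid, (Z)-2-methylbut-2-enoic acid | C/C=C(/C)C(=O)O | starting material
17 | (Z)-2-methylbut-2-enoic 2,4,6-trichlorobenzoic anhydride | C/C=C(/C)C(=O)OC(=O)c1c(Cl)cc(Cl)cc1Cl | intermediate (not isolated)
18 | lithium (1R)-2,2-dimethyl-1-(1,4,5,8-tetramethoxynaphthalen-2-yl)cyclobutan-1-olate | [Li+].[O-][C@]1(c2cc(OC)c3c(OC)ccc(OC)c3c2OC)CCC1(C)C | intermediate (not isolated)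
19 | (1R)-2,2-dimethyl-1-(1,4,5,8-tetramethoxynaphthalen-2-yl)cyclobutyl (2Z)-2-methylbut-2-enoate | C/C=C(/C)C(=O)O[C@]1(c2cc(OC)c3c(OC)ccc(OC)c3c2OC)CCC1(C)C | intermediate
20 | (1R)-1-(5,8-dimethoxy-1,4-dioxo-1,4-dihydronaphthalen-2-yl)-2,2-dimethylcyclobutyl (2Z)-2-methylbut-2-enoate | C/C=C(/C)C(=O)O[C@]1(C2=CC(=O)c3c(OC)ccc(OC)c3C2=O)CCC1(C)C | intermediate (not isolated)
21 | (1R)-1-(1,4-dimethoxy-5,8-dioxo-5,8-dihydronaphthalen-2-yl)-2,2-dimethylcyclobutyl (2Z)-2-methylbut-2-enoate | C/C=C(/C)C(=O)O[C@]1(c2cc(OC)c3C(=O)C=CC(=O)c3c2OC)CCC1(C)C | intermediate (not isolated)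
22 | (1R)-2,2-dimethyl-1-(1,4,5,8-tetraoxo-1,4,5,8-tetrahydronaphthalen-2-yl)cyclobutyl (2Z)-2-methylbut-2-enoate | C/C=C(/C)C(=O)O[C@]1(C2=CC(=O)C3=C(C2=O)C(=O)C=CC3=O)CCC1(C)C | intermediate (not isolated)
23 | (1R)-1-(5,8-dihydroxy-1,4-dioxo-1,4-dihydronaphthalen-2-yl)-2,2-dimethylcyclobutyl (2Z)-2-methylbut-2-enoate | C/C=C(/C)C(=O)O[C@]1(C2=CC(=O)c3c(O)ccc(O)c3C2=O)CCC1(C)C | target

## Step count and least certain steps

Total: 10 steps. Longest linear sequence: 10 steps, from naphthazarin 1 to 23. Amide 7 and angelic acid 16 enter as bought materials.

**Step 4 (key step).** The electron-rich arene may compete with the alkyne for the keteniminium ion, the electron-rich alkyne may oligomerise under the cationic conditions, and the aryl-conjugated iminium salt 9 may hydrolyse slowly. The fallback drops the cycloaddition and attaches the aryl group to a ready-made four-membered ring. It sets out from 3 and returns at 10.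
- Bromination of 3 with N-bromosuccinimide should give 2-bromo-1,4,5,8-tetramethoxynaphthalene F1.
- Halogen–lithium exchange with n-BuLi at −78 °C would give (1,4,5,8-tetramethoxynaphthalen-2-yl)lithium F2.
- Separately, dimethylketene F3, generated from isobutyryl chloride and triethylamine, would be trapped with ethoxyacetylene to give 3-ethoxy-4,4-dimethylcyclobut-2-en-1-one F4.
- Addition of F2 to the carbonyl of F4 should give 3-ethoxy-4,4-dimethyl-1-(1,4,5,8-tetramethoxynaphthalen-2-yl)cyclobut-2-en-1-ol F5.
- Dilute HCl would hydrolyse the enol ether of F5 and dehydrate it (Stork–Danheiser transposition) to 10. The gem-dimethyl carbon is bonded to both the old and the new carbonyl carbon, so only this one enone can result.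

**Step 5.** The β-carbon is flanked by a quaternary carbon and an ortho-methoxy aryl group, so the copper–boryl addition may be slow, and the facial discrimination by the ligand may be poor. The fallback gives up catalyst control. It sets out from 10 and returns at 11. Borylation with an achiral, more reactive catalyst (CuCl, NaOtBu, Xantphos, B2pin2, MeOH) should give racemic 2,2-dimethyl-3-(4,4,5,5-tetramethyl-1,3,2-dioxaborolan-2-yl)-3-(1,4,5,8-tetramethoxynaphthalen-2-yl)cyclobutan-1-one F6. The enantiomers of F6 would be separated by preparative chromatography on a chiral stationary phase, and the R enantiomer is 11.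

**Step 7 (with step 6).** Hydrazone formation may stall at the carbonyl next to the quaternary carbon, and the diazene decomposition may be accompanied by loss of the boronate or by ring fragmentation. The fallback replaces the hydrazone route by a radical deoxygenation. It sets out from 11 and returns at 14.
- NaBH4 in MeOH should reduce 11 to 2,2-dimethyl-3-(4,4,5,5-tetramethyl-1,3,2-dioxaborolan-2-yl)-3-(1,4,5,8-tetramethoxynaphthalen-2-yl)cyclobutan-1-ol F7, as a mixture of epimers at the carbinol carbon.
- 1,1'-Thiocarbonyldiimidazole would convert F7 into the O-cyclobutyl 1H-imidazole-1-carbothioate F8.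
- Bu3SnH with AIBN in toluene at 80 °C (Barton–McCombie deoxygenation) would give 14.

**Step 9.** The tertiary alkoxide 18 is very hindered, so acylation may be incomplete, and any excess base may isomerise the angelate to the E ester. The fallback builds the Z alkene on the ester instead of transferring it. It sets out from 15 and returns at 19. Alkoxide 18, made from 15 as before, would be acylated with 2-[bis(2,2,2-trifluoroethoxy)phosphoryl]propanoyl chloride to give (1R)-2,2-dimethyl-1-(1,4,5,8-tetramethoxynaphthalen-2-yl)cyclobutyl 2-[bis(2,2,2-trifluoroethoxy)phosphoryl]propanoate F9. A Still–Gennari olefination of F9 with acetaldehyde (KN(SiMe3)2, 18-crown-6, THF, −78 °C) should then give the Z ester 19.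

**Step 10.** The strongly acidic medium may ionise the tertiary ester while C1' is still attached to the electron-rich tetramethoxynaphthalene. The second oxidation may stall once one ring has become a quinone. The very electrophilic tetraone may add water before it is reduced, and excess dithionite may over-reduce the naphthazarin until air restores it. The fallback splits the deprotection into a mild oxidation of one ring and a non-oxidative cleavage of the remaining ethers. It sets out from 19 and returns at 23.
- (NH4)2Ce(NO3)6 in MeCN/H2O at 0 °C (tetravalent cerium) should oxidise one ring only and give 20 and 21, which would be taken on together as the mixture.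
- BCl3 in CH2Cl2 at −78 to −20 °C, followed by water, binds between each quinone carbonyl and its peri-methoxy group and would remove the two remaining methyl groups by chelation-assisted cleavage.
- Both isomers should give 23, because the naphthazarin tautomers equilibrate.

## Further compounds

F1 | step 4 | 2-bromo-1,4,5,8-tetramethoxynaphthalene | Brc1cc(OC)c2c(OC)ccc(OC)c2c1OC
F2 | step 4 | (1,4,5,8-tetramethoxynaphthalen-2-yl)lithium | [Li]c1cc(OC)c2c(OC)ccc(OC)c2c1OC
F3 | step 4 | dimethylketene | CC(C)=C=O
F4 | step 4 | 3-ethoxy-4,4-dimethylcyclobut-2-en-1-one | CCOC1=CC(=O)C1(C)C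
F5 | step 4 | 3-ethoxy-4,4-dimethyl-1-(1,4,5,8-tetramethoxynaphthalen-2-yl)cyclobut-2-en-1-ol (racemic) | CCOC1=CC(O)(c2cc(OC)c3c(OC)ccc(OC)c3c2OC)C1(C)C
F6 | step 5 | racemic 2,2-dimethyl-3-(4,4,5,5-tetramethyl-1,3,2-dioxaborolan-2-yl)-3-(1,4,5,8-tetramethoxynaphthalen-2-yl)cyclobutan-1-one | CC1(C)OB(OC1(C)C)C1(c2cc(OC)c3c(OC)ccc(OC)c3c2OC)CC(=O)C1(C)C
F7 | step 7 | 2,2-dimethyl-3-(4,4,5,5-tetramethyl-1,3,2-dioxaborolan-2-yl)-3-(1,4,5,8-tetramethoxynaphthalen-2-yl)cyclobutan-1-ol (boron-bearing centre as in 11, both epimers at the carbinol carbon) | CC1(C)OB(OC1(C)C)[C@]1(c2cc(OC)c3c(OC)ccc(OC)c3c2OC)CC(O)C1(C)C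
F8 | step 7 | O-[2,2-dimethyl-3-(4,4,5,5-tetramethyl-1,3,2-dioxaborolan-2-yl)-3-(1,4,5,8-tetramethoxynaphthalen-2-yl)cyclobutyl] 1H-imidazole-1-carbothioate (boron-bearing centre as in 11) | CC1(C)OB(OC1(C)C)[C@]1(c2cc(OC)c3c(OC)ccc(OC)c3c2OC)CC(OC(=S)n2ccnc2)C1(C)C
F9 | step 9 | (1R)-2,2-dimethyl-1-(1,4,5,8-tetramethoxynaphthalen-2-yl)cyclobutyl 2-[bis(2,2,2-trifluoroethoxy)phosphoryl]propanoate (both epimers at the phosphonate carbon) | CC(C(=O)O[C@]1(c2cc(OC)c3c(OC)ccc(OC)c3c2OC)CCC1(C)C)P(=O)(OCC(F)(F)F)OCC(F)(F)F
F0 | step 10 | none | none
A1 | alternative 1 | 3,6-dimethoxy-2-(trimethylsilyl)phenyl trifluoromethanesulfonate | COc1ccc(OC)c(OS(=O)(=O)C(F)(F)F)c1[Si](C)(C)C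
A2 | alternative 1 | 3,6-dimethoxybenzyne | COC1=CC=C(OC)C#C1
A3 | alternative 1 | (1R)-1-(furan-3-yl)-2,2-dimethylcyclobutyl (2Z)-2-methylbut-2-enoate | C/C=C(/C)C(=O)O[C@]1(c2ccoc2)CCC1(C)C
A4 | alternative 1 | (1R)-1-(5,8-dimethoxy-1,4-dihydro-1,4-epoxynaphthalen-2-yl)-2,2-dimethylcyclobutyl (2Z)-2-methylbut-2-enoate (mixture at the bridgeheads) | C/C=C(/C)C(=O)O[C@]1(C2=CC3OC2c2c(OC)ccc(OC)c23)CCC1(C)C
A5 | alternative 2 | (2S)-2-(2,5-dimethoxyphenyl)-2-hydroxy-5,5-dimethylcyclopentan-1-one | O[C@]1(c2cc(OC)ccc2OC)CCC(C)(C)C1=O
A6 | alternative 2 | (1R)-1-(2,5-dimethoxyphenyl)-2,2-dimethylcyclobutan-1-ol | O[C@]1(c2cc(OC)ccc2OC)CCC1(C)C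
A7 | alternative 3 | (1S)-4-chloro-2,2-dimethyl-1-(1,4,5,8-tetramethoxynaphthalen-2-yl)butyl N,N-diisopropylcarbamate | CC(C)N(C(C)C)C(=O)O[C@H](c1cc(OC)c2c(OC)ccc(OC)c2c1OC)C(C)(C)CCCl
A8 | alternative 3 | (1R)-2,2-dimethyl-1-(1,4,5,8-tetramethoxynaphthalen-2-yl)cyclobutyl N,N-diisopropylcarbamate | CC(C)N(C(C)C)C(=O)O[C@]1(c2cc(OC)c3c(OC)ccc(OC)c3c2OC)CCC1(C)C
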